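**Retrosynthetic overview**
- The target comes from a ten-membered 8,9-diol by O8-isobutyrylation, O9-acetylation and desilylation; the carbocycle is closed last by ring-closing metathesis at C1=C10 (ring-cis enoate).
- The metathesis substrate is a trans α-methylene-γ-butyrolactone, formed first by stereospecific allylboration–lactonisation (C6–C7, sets C6 and C7) of a (2E)-enal with a (Z)-2-(methoxycarbonyl)allylboronate.
- The allylboronate comes from an ynoate; the key C7–C8 bond is made by a visible-light decarboxylative radical alkoxycarbonylethynylation of an L-tartrate-derived dioxolane acid (C8 re-formed trans to C9). The C10 acrylate comes from Pd-catalysed hydromethoxycarbonylation of a terminal alkyne.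
- The enal comes from but-2-yne-1,4-diol (trans-hydroalumination/iodination fixes the C4=C5 geometry) and (S)-epichlorohydrin (C2), followed by one-carbon homologation to the vinyl carbinol.
- Ring order: γ-lactone (step 13), then the ten-membered ring (step 14).

Assumption: locants follow germacranolide numbering of the target (C12 lactone carbonyl, lactone O on C6, C14 = CO2Me on C10, C15 = CH2O on C4); the given SMILES is taken as the absolute configuration (2S,6R,7S,8S,9S).

Step 1
Reactants: 1 but-2-yne-1,4-diol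
Product: 2 4-[(tert-butyldiphenylsilyl)oxy]but-2-yn-1-ol
Conditions: NaH (1.0 equiv), THF, 0 °C; TBDPSCl (1.0 equiv), 1 (3 equiv), 0 °C to rt
Reagents that add atoms: tert-butyl(chloro)diphenylsilane, CC(C)(C)[Si](Cl)(c1ccccc1)c1ccccc1
Why: Monosilylation of a symmetrical diol through its monosodium alkoxide with the diol in excess gives the mono-ether cleanly (O-silylation); no stereocentre is involved.

Step 2
Reactants: 2 4-[(tert-butyldiphenylsilyl)oxy]but-2-yn-1-ol
Product: 4 (2Z)-4-[(tert-butyldiphenylsilyl)oxy]-3-iodobut-2-en-1-ol, via sodium alkenylalanate 3 (not isolated)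
Conditions: NaAlH2(OCH2CH2OMe)2 (1.5 equiv), THF, 0 °C to rt; then I2, −78 °C; aq. Rochelle salt
Reagents that add atoms: iodine, [I][I]
Why: Hydroxyl-directed trans-hydroalumination of the propargylic alcohol places Al on the distal alkyne carbon in a five-membered chelate, and iodinolysis with retention gives the vinyl iodide with I cis to CH2OH, which fixes the later C4=C5 geometry.

Step 3
Reactants: 4 (2Z)-4-[(tert-butyldiphenylsilyl)oxy]-3-iodobut-2-en-1-ol
Product: 5 (2Z)-1-[(tert-butyldiphenylsilyl)oxy]-2-iodo-4-[(triethylsilyl)oxy]but-2-ene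
Conditions: Et3SiCl, imidazole, CH2Cl2, 0 °C
Reagents that add atoms: chlorotriethylsilane, CC[Si](Cl)(CC)CC
Why: Routine O-silylation; the triethylsilyl ether masks the acidic OH for the lithiation and is the one silyl group that step 6 can oxidise directly.

Step 4
Reactants: 5 (2Z)-1-[(tert-butyldiphenylsilyl)oxy]-2-iodo-4-[(triethylsilyl)oxy]but-2-ene; 6 (S)-epichlorohydrin [(2S)-2-(chloromethyl)oxirane]
Product: 8 (2S,4E)-1-chloro-4-{[(tert-butyldiphenylsilyl)oxy]methyl}-6-[(triethylsilyl)oxy]hex-4-en-2-ol, via alkenyllithium 7 (not isolated)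
Conditions: t-BuLi (2.05 equiv), Et2O, −78 °C; then BF3·OEt2, 6, −78 °C; H2O
Reagents that add atoms: none
Why: Iodine–lithium exchange at −78 °C in ether retains the alkene geometry (the low temperature suppresses 1,4-silyl migration and β-elimination), and BF3-promoted SN2 opening of the epoxide at its CH2 terminus leaves the bought stereocentre untouched as C2.

Step 5
Reactants: 8 (2S,4E)-1-chloro-4-{[(tert-butyldiphenylsilyl)oxy]methyl}-6-[(triethylsilyl)oxy]hex-4-en-2-ol
Product: 11 (3S,5E)-3-[(tert-butyldimethylsilyl)oxy]-5-{[(tert-butyldiphenylsilyl)oxy]methyl}-7-[(triethylsilyl)oxy]hepta-1,5-diene, via epoxide 9 (not isolated), via lithium alkoxide 10 (not isolated)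
Conditions: Me3S+ I− (3.5 equiv), n-BuLi (3.3 equiv), THF, −20 °C to rt; then TBSOTf, −78 to 0 °C
Reagents that add atoms: trimethylsulfonium iodide, C[S+](C)C.[I-]; tert-butyldimethylsilyl trifluoromethanesulfonate, CC(C)(C)[Si](C)(C)OS(=O)(=O)C(F)(F)F
Why: The alkoxide closes to the terminal epoxide, dimethylsulfonium methylide opens it at CH2 and the betaine eliminates Me2S to the vinyl carbinol (sulfonium-ylide one-carbon homologation of an epoxide to an allylic alcohol), and the alkoxide is silylated in the same flask; no bond to C2 is broken, so it stays S.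

Step 6
Reactants: 11 (3S,5E)-3-[(tert-butyldimethylsilyl)oxy]-5-{[(tert-butyldiphenylsilyl)oxy]methyl}-7-[(triethylsilyl)oxy]hepta-1,5-diene
Product: 12 (2E,5S)-5-[(tert-butyldimethylsilyl)oxy]-3-{[(tert-butyldiphenylsilyl)oxy]methyl}hepta-2,6-dienal
Conditions: (COCl)2, DMSO, CH2Cl2, −78 to −40 °C; Et3N, −78 °C to rt
Reagents that add atoms: none
Why: Swern oxidation converts a primary triethylsilyl ether directly into the aldehyde while the TBS and TBDPS ethers survive, and the cold conditions keep the enal geometry (C6 cis to C3).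

Step 7
Reactants: 13 methyl prop-2-ynoate
Product: 14 methyl 3-bromoprop-2-ynoate
Conditions: N-bromosuccinimide, AgNO3 (10 mol %), acetone, rt, dark
Reagents that add atoms: N-bromosuccinimide, BrN1C(=O)CCC1=O
Why: Silver-catalysed electrophilic bromination of the terminal alkyne C–H gives the bromoalkyne, used without storage.

Step 8
Reactants: 15 dimethyl (4R,5R)-2,2-dimethyl-1,3-dioxolane-4,5-dicarboxylate
Product: 16 (4R,5R)-5-(methoxycarbonyl)-2,2-dimethyl-1,3-dioxolane-4-carboxylic acid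
Conditions: KOH (1.0 equiv), MeOH, 0 °C to rt; then aq. HCl
Reagents that add atoms: potassium hydroxide, [K+].[OH-]
Why: Mono-saponification of the C2-symmetric diester stops after one ester because the carboxylate deactivates the second; both tartrate stereocentres are untouched.

Step 9
Reactants: 16 (4R,5R)-5-(methoxycarbonyl)-2,2-dimethyl-1,3-dioxolane-4-carboxylic acid
Product: 18 (4R,5S)-5-ethynyl-2,2-dimethyl-1,3-dioxolane-4-carboxylic acid, via aldehyde acid 17 (not isolated)
Conditions: i-Bu2AlH (2.2 equiv), CH2Cl2, −78 °C; then MeOH, K2CO3, dimethyl (1-diazo-2-oxopropyl)phosphonate, 0 °C to rt; aq. citric acid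
Reagents that add atoms: dimethyl (1-diazo-2-oxopropyl)phosphonate, COP(=O)(OC)C(=[N+]=[N-])C(C)=O
Why: The aluminium carboxylate is inert at −78 °C while the ester is reduced to the aluminium hemiacetal, which releases the aldehyde for Seyferth–Gilbert homologation with the Ohira–Bestmann reagent; the trans-dioxolane is the stable epimer, so C9 is retained (its descriptor changes to S only by the sequence rule).

Step 10
Reactants: 18 (4R,5S)-5-ethynyl-2,2-dimethyl-1,3-dioxolane-4-carboxylic acid; 14 methyl 3-bromoprop-2-ynoate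
Product: 20 methyl 3-[(4S,5S)-5-ethynyl-2,2-dimethyl-1,3-dioxolan-4-yl]prop-2-ynoate, via N-acyloxyphthalimide 19 (not isolated)
Conditions: N-hydroxyphthalimide, N,N′-diisopropylcarbodiimide, DMAP (cat.), CH2Cl2, rt; then 14 (2 equiv), Hantzsch ester (1.5 equiv), 4CzIPN (1 mol %), DMF, 450 nm LEDs, rt
Reagents that add atoms: none
Why: Proposed new method: a visible-light decarboxylative alkoxycarbonylethynylation in which single-electron reduction of 19 (photoexcited 4CzIPN/Hantzsch ester) releases CO2 and the nucleophilic dioxolan-4-yl radical, which adds to the bromine-bearing β-carbon of the electrophilic bromopropiolate on the face anti to the C5 ethynyl group, after which the α-ester vinyl radical expels Br• (reduced by the Hantzsch ester radical), so the C7–C8 bond is formed and C8 is reset trans to the bought C9 centre; the closest known reaction type is the photoredox decarboxylative alkynylation of redox-active esters with alkynyl sulfones, aryl bromoalkynes or ethynylbenziodoxolones, which has not been shown with a propiolate-transfer reagent.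

Step 11
Reactants: 20 methyl 3-[(4S,5S)-5-ethynyl-2,2-dimethyl-1,3-dioxolan-4-yl]prop-2-ynoate
Product: 21 methyl 2-[(4S,5S)-5-(3-methoxy-3-oxoprop-1-yn-1-yl)-2,2-dimethyl-1,3-dioxolan-4-yl]prop-2-enoate
Conditions: CO (20 bar), MeOH (5 equiv), Pd(OAc)2 (2 mol %), 2-(diphenylphosphino)pyridine (8 mol %), MsOH (5 mol %), CH2Cl2, 45 °C
Reagents that add atoms: carbon monoxide, [C-]#[O+]; methanol, CO
Why: Drent-type palladium hydride catalysed Markovnikov hydromethoxycarbonylation is selective for the terminal alkyne over the internal electron-poor ynoate and gives the 2-substituted acrylate (C10, C14 and the CH2 later lost in metathesis); the limited MeOH and acid load spare the acetonide.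

Step 12
Reactants: 21 methyl 2-[(4S,5S)-5-(3-methoxy-3-oxoprop-1-yn-1-yl)-2,2-dimethyl-1,3-dioxolan-4-yl]prop-2-enoate
Product: 23 methyl (2Z)-3-[(4S,5S)-5-(3-methoxy-3-oxoprop-1-en-2-yl)-2,2-dimethyl-1,3-dioxolan-4-yl]-2-[(4,4,5,5-tetramethyl-1,3,2-dioxaborolan-2-yl)methyl]prop-2-enoate, via alkenylalane 22 (not isolated)
Conditions: i-Bu2AlH (1.1 equiv), HMPA, THF, 0 °C; then ICH2Bpin, 0 °C to rt
Reagents that add atoms: 2-(iodomethyl)-4,4,5,5-tetramethyl-1,3,2-dioxaborolane, ICB1OC(C)(C)C(C)(C)O1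
Why: The i-Bu2AlH–HMPA complex adds H–Al syn across the ynoate (Al on the α-carbon) without copper and so leaves the α-substituted acrylate alone, and C-alkylation with retention (Hall-type conjugate reduction/borylmethylation) gives the allylboronate with the dioxolanyl group cis to CO2Me and trans to CH2B.

Step 13
Reactants: 23 methyl (2Z)-3-[(4S,5S)-5-(3-methoxy-3-oxoprop-1-en-2-yl)-2,2-dimethyl-1,3-dioxolan-4-yl]-2-[(4,4,5,5-tetramethyl-1,3,2-dioxaborolan-2-yl)methyl]prop-2-enoate; 12 (2E,5S)-5-[(tert-butyldimethylsilyl)oxy]-3-{[(tert-butyldiphenylsilyl)oxy]methyl}hepta-2,6-dienal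
Product: 25 (4S,5R)-5-[(1E,4S)-4-[(tert-butyldimethylsilyl)oxy]-2-{[(tert-butyldiphenylsilyl)oxy]methyl}hexa-1,5-dien-1-yl]-4-[(4S,5S)-5-(3-methoxy-3-oxoprop-1-en-2-yl)-2,2-dimethyl-1,3-dioxolan-4-yl]-3-methylideneoxolan-2-one, via pinacol borate 24 (not isolated)
Conditions: Sc(OTf)3 (10 mol %), PhMe, −20 °C to rt; then PPTS (cat.), 50 °C
Reagents that add atoms: none
Why: Lewis acid-catalysed type 1 allylboration through a closed chair transition state gives the anti adduct and hence the trans lactone (C6 and C7) because the γ-substituent is trans to CH2B, while A(1,3) strain with the ester holds H-8 in the alkene plane so the aldehyde adds anti to the C8–C9 bond (C7 set by the tartrate-derived C8), and the borate then closes onto the methyl ester (tandem allylboration–lactonisation).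

Step 14
Reactants: 25 (4S,5R)-5-[(1E,4S)-4-[(tert-butyldimethylsilyl)oxy]-2-{[(tert-butyldiphenylsilyl)oxy]methyl}hexa-1,5-dien-1-yl]-4-[(4S,5S)-5-(3-methoxy-3-oxoprop-1-en-2-yl)-2,2-dimethyl-1,3-dioxolan-4-yl]-3-methylideneoxolan-2-one
Product: 26 methyl (2S,6R,7S,8S,9S)-2-[(tert-butyldimethylsilyl)oxy]-15-[(tert-butyldiphenylsilyl)oxy]-8,9-(isopropylidenedioxy)germacra-1(10)E,4E,11(13)-trien-12,6-olid-14-oate
Conditions: second-generation Hoveyda–Grubbs catalyst RuCl2(H2IMes)(=CH-C6H4-2-Oi-Pr) (15 mol %), 1,4-benzoquinone (cat.), PhMe (1 mM), 80 °C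
Reagents that add atoms: none
Why: Ring-closing metathesis between the vinyl carbinol and the 2-substituted acrylate releases ethene, and the ten-membered ring already holding the cis C4=C5 alkene and the trans lactone accommodates only the ring-cis C1=C10 enoate (C2 cis to C9); the exocyclic methylene and the trisubstituted alkene are poor metathesis partners.

Step 15
Reactants: 26 methyl (2S,6R,7S,8S,9S)-2-[(tert-butyldimethylsilyl)oxy]-15-[(tert-butyldiphenylsilyl)oxy]-8,9-(isopropylidenedioxy)germacra-1(10)E,4E,11(13)-trien-12,6-olid-14-oate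
Product: 27 methyl (2S,6R,7R,8S,9S)-2-[(tert-butyldimethylsilyl)oxy]-15-[(tert-butyldiphenylsilyl)oxy]-8,9-dihydroxygermacra-1(10)E,4E,11(13)-trien-12,6-olid-14-oate
Conditions: 80 % aq. AcOH, 40 °C
Reagents that add atoms: none
Why: Mild acid hydrolysis removes the isopropylidene acetal while the secondary TBS and primary TBDPS ethers and the lactone survive; no centre is touched (the C7 descriptor changes only by the sequence rule).

Step 16
Reactants: 27 methyl (2S,6R,7R,8S,9S)-2-[(tert-butyldimethylsilyl)oxy]-15-[(tert-butyldiphenylsilyl)oxy]-8,9-dihydroxygermacra-1(10)E,4E,11(13)-trien-12,6-olid-14-oate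
Product: 28 methyl (2S,6R,7S,8S,9S)-2-[(tert-butyldimethylsilyl)oxy]-15-[(tert-butyldiphenylsilyl)oxy]-9-hydroxy-8-(2-methylpropanoyloxy)germacra-1(10)E,4E,11(13)-trien-12,6-olid-14-oate
Conditions: (i-PrCO)2O (1.1 equiv), 2,4,6-collidine, DMAP (5 mol %), CH2Cl2, −40 °C
Reagents that add atoms: 2-methylpropanoic anhydride, CC(C)C(=O)OC(=O)C(C)C
Why: Kinetically controlled regioselective O-acylation goes to the ordinary secondary C8 hydroxyl because the C9 hydroxyl is allylic to the enoate carbon, hydrogen-bonded to the C14 carbonyl and less nucleophilic (if the preference proves opposite, the two anhydrides are used in reverse order to reach 29).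

Step 17
Reactants: 28 methyl (2S,6R,7S,8S,9S)-2-[(tert-butyldimethylsilyl)oxy]-15-[(tert-butyldiphenylsilyl)oxy]-9-hydroxy-8-(2-methylpropanoyloxy)germacra-1(10)E,4E,11(13)-trien-12,6-olid-14-oate
Product: 29 methyl (2S,6R,7S,8S,9S)-9-acetoxy-2-[(tert-butyldimethylsilyl)oxy]-15-[(tert-butyldiphenylsilyl)oxy]-8-(2-methylpropanoyloxy)germacra-1(10)E,4E,11(13)-trien-12,6-olid-14-oate
Conditions: Ac2O, pyridine, DMAP (cat.), CH2Cl2, 0 °C to rt
Reagents that add atoms: acetic anhydride, CC(=O)OC(C)=O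
Why: DMAP-catalysed acetylation of the remaining hydroxyl under non-equilibrating conditions avoids acyl migration and translactonisation.

Step 18
Reactants: 29 methyl (2S,6R,7S,8S,9S)-9-acetoxy-2-[(tert-butyldimethylsilyl)oxy]-15-[(tert-butyldiphenylsilyl)oxy]-8-(2-methylpropanoyloxy)germacra-1(10)E,4E,11(13)-trien-12,6-olid-14-oate
Product: 30 methyl (2S,6R,7S,8S,9S)-9-acetoxy-2,15-dihydroxy-8-(2-methylpropanoyloxy)germacra-1(10)E,4E,11(13)-trien-12,6-olid-14-oate
Conditions: HF·pyridine, pyridine, THF, 0 °C to rt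
Reagents that add atoms: none
Why: Buffered fluoride desilylation cleaves both silyl ethers without touching the esters, the lactone or the exocyclic enoate and gives the target.

**Compound list**
1 | but-2-yne-1,4-diol | OCC#CCO | starting material
2 | 4-[(tert-butyldiphenylsilyl)oxy]but-2-yn-1-ol | OCC#CCO[Si](c1ccccc1)(c1ccccc1)C(C)(C)C | intermediate
3 | sodium alkenylalanate: five-membered O–Al–C chelate, Al(OCH2CH2OMe)2 bridging the C6 oxygen and alkene carbon C4, H on C5 trans to Al | [Na+].COCCO[Al-]1(OCCOC)OCC=C1CO[Si](c2ccccc2)(c2ccccc2)C(C)(C)C | intermediate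
4 | (2Z)-4-[(tert-butyldiphenylsilyl)oxy]-3-iodobut-2-en-1-ol | OC/C=C(\I)CO[Si](c1ccccc1)(c1ccccc1)C(C)(C)C | intermediate
5 | (2Z)-1-[(tert-butyldiphenylsilyl)oxy]-2-iodo-4-[(triethylsilyl)oxy]but-2-ene | CC[Si](CC)(CC)OC/C=C(\I)CO[Si](c1ccccc1)(c1ccccc1)C(C)(C)C | intermediate
6 | (S)-epichlorohydrin, (2S)-2-(chloromethyl)oxirane | ClC[C@@H]1CO1 | starting material
7 | alkenyllithium from 5 (Li in place of I, geometry retained) | CC[Si](CC)(CC)OC/C=C(\[Li])CO[Si](c1ccccc1)(c1ccccc1)C(C)(C)C | intermediate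
8 | (2S,4E)-1-chloro-4-{[(tert-butyldiphenylsilyl)oxy]methyl}-6-[(triethylsilyl)oxy]hex-4-en-2-ol | ClC[C@@H](O)C/C(=C\CO[Si](CC)(CC)CC)CO[Si](c1ccccc1)(c1ccccc1)C(C)(C)C | intermediate
9 | (2S)-2-[(2E)-2-{[(tert-butyldiphenylsilyl)oxy]methyl}-4-[(triethylsilyl)oxy]but-2-en-1-yl]oxirane | C1[C@@H](O1)C/C(=C\CO[Si](CC)(CC)CC)CO[Si](c2ccccc2)(c2ccccc2)C(C)(C)C | intermediate
10 | lithium (3S,5E)-5-{[(tert-butyldiphenylsilyl)oxy]methyl}-7-[(triethylsilyl)oxy]hepta-1,5-dien-3-olate | C=C[C@@H](O[Li])C/C(=C\CO[Si](CC)(CC)CC)CO[Si](c1ccccc1)(c1ccccc1)C(C)(C)C | intermediate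
11 | (3S,5E)-3-[(tert-butyldimethylsilyl)oxy]-5-{[(tert-butyldiphenylsilyl)oxy]methyl}-7-[(triethylsilyl)oxy]hepta-1,5-diene | C=C[C@@H](O[Si](C)(C)C(C)(C)C)C/C(=C\CO[Si](CC)(CC)CC)CO[Si](c1ccccc1)(c1ccccc1)C(C)(C)C | intermediate
12 | (2E,5S)-5-[(tert-butyldimethylsilyl)oxy]-3-{[(tert-butyldiphenylsilyl)oxy]methyl}hepta-2,6-dienal | C=C[C@@H](O[Si](C)(C)C(C)(C)C)C/C(=C\C=O)CO[Si](c1ccccc1)(c1ccccc1)C(C)(C)C | intermediate
13 | methyl prop-2-ynoate (methyl propiolate) | C#CC(=O)OC | starting material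
14 | methyl 3-bromoprop-2-ynoate | BrC#CC(=O)OC | intermediate
15 | dimethyl (4R,5R)-2,2-dimethyl-1,3-dioxolane-4,5-dicarboxylate (dimethyl 2,3-O-isopropylidene-L-tartrate) | COC(=O)[C@@H]1OC(C)(C)O[C@H]1C(=O)OC | starting material
16 | (4R,5R)-5-(methoxycarbonyl)-2,2-dimethyl-1,3-dioxolane-4-carboxylic acid | OC(=O)[C@@H]1OC(C)(C)O[C@H]1C(=O)OC | intermediate
17 | (4R,5R)-5-formyl-2,2-dimethyl-1,3-dioxolane-4-carboxylic acid (present as its aluminium derivative) | OC(=O)[C@@H]1OC(C)(C)O[C@H]1C=O | intermediate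
18 | (4R,5S)-5-ethynyl-2,2-dimethyl-1,3-dioxolane-4-carboxylic acid (trans) | OC(=O)[C@@H]1OC(C)(C)O[C@H]1C#C | intermediate
19 | 1,3-dioxoisoindolin-2-yl (4R,5S)-5-ethynyl-2,2-dimethyl-1,3-dioxolane-4-carboxylate | O=C(ON1C(=O)c2ccccc2C1=O)[C@@H]3OC(C)(C)O[C@H]3C#C | intermediate
20 | methyl 3-[(4S,5S)-5-ethynyl-2,2-dimethyl-1,3-dioxolan-4-yl]prop-2-ynoate (trans) | COC(=O)C#C[C@@H]1OC(C)(C)O[C@H]1C#C | intermediate
21 | methyl 2-[(4S,5S)-5-(3-methoxy-3-oxoprop-1-yn-1-yl)-2,2-dimethyl-1,3-dioxolan-4-yl]prop-2-enoate | COC(=O)C#C[C@@H]1OC(C)(C)O[C@H]1C(=C)C(=O)OC | intermediate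
22 | methyl (2E)-2-[bis(2-methylpropyl)alumanyl]-3-[(4S,5S)-5-(3-methoxy-3-oxoprop-1-en-2-yl)-2,2-dimethyl-1,3-dioxolan-4-yl]prop-2-enoate (Al cis to H-3) | COC(=O)/C([Al](CC(C)C)CC(C)C)=C\[C@@H]1OC(C)(C)O[C@H]1C(=C)C(=O)OC | intermediate
23 | methyl (2Z)-3-[(4S,5S)-5-(3-methoxy-3-oxoprop-1-en-2-yl)-2,2-dimethyl-1,3-dioxolan-4-yl]-2-[(4,4,5,5-tetramethyl-1,3,2-dioxaborolan-2-yl)methyl]prop-2-enoate | COC(=O)/C(CB1OC(C)(C)C(C)(C)O1)=C\[C@@H]2OC(C)(C)O[C@H]2C(=C)C(=O)OC | intermediate
24 | methyl (3S,4R,5E,8S)-8-[(tert-butyldimethylsilyl)oxy]-6-{[(tert-butyldiphenylsilyl)oxy]methyl}-3-[(4S,5S)-5-(3-methoxy-3-oxoprop-1-en-2-yl)-2,2-dimethyl-1,3-dioxolan-4-yl]-2-methylidene-4-[(4,4,5,5-tetramethyl-1,3,2-dioxaborolan-2-yl)oxy]deca-5,9-dienoate | COC(=O)C(=C)[C@@H]([C@H](OB1OC(C)(C)C(C)(C)O1)/C=C(/CO[Si](c2ccccc2)(c2ccccc2)C(C)(C)C)C[C@H](O[Si](C)(C)C(C)(C)C)C=C)[C@@H]3OC(C)(C)O[C@H]3C(=C)C(=O)OC | intermediate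
25 | (4S,5R)-5-[(1E,4S)-4-[(tert-butyldimethylsilyl)oxy]-2-{[(tert-butyldiphenylsilyl)oxy]methyl}hexa-1,5-dien-1-yl]-4-[(4S,5S)-5-(3-methoxy-3-oxoprop-1-en-2-yl)-2,2-dimethyl-1,3-dioxolan-4-yl]-3-methylideneoxolan-2-one | C=C1C(=O)O[C@H](/C=C(/CO[Si](c2ccccc2)(c2ccccc2)C(C)(C)C)C[C@H](O[Si](C)(C)C(C)(C)C)C=C)[C@H]1[C@@H]3OC(C)(C)O[C@H]3C(=C)C(=O)OC | intermediate
26 | methyl (2S,6R,7S,8S,9S)-2-[(tert-butyldimethylsilyl)oxy]-15-[(tert-butyldiphenylsilyl)oxy]-8,9-(isopropylidenedioxy)germacra-1(10)E,4E,11(13)-trien-12,6-olid-14-oate | C=C1C(=O)O[C@@H]2/C=C(/CO[Si](c3ccccc3)(c3ccccc3)C(C)(C)C)C[C@H](O[Si](C)(C)C(C)(C)C)/C=C(/C(=O)OC)[C@@H]4OC(C)(C)O[C@H]4[C@@H]12 | intermediate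
27 | methyl (2S,6R,7R,8S,9S)-2-[(tert-butyldimethylsilyl)oxy]-15-[(tert-butyldiphenylsilyl)oxy]-8,9-dihydroxygermacra-1(10)E,4E,11(13)-trien-12,6-olid-14-oate (same spatial arrangement as 26) | C=C1C(=O)O[C@@H]2/C=C(/CO[Si](c3ccccc3)(c3ccccc3)C(C)(C)C)C[C@H](O[Si](C)(C)C(C)(C)C)/C=C(/C(=O)OC)[C@H](O)[C@@H](O)[C@@H]12 | intermediate
28 | methyl (2S,6R,7S,8S,9S)-2-[(tert-butyldimethylsilyl)oxy]-15-[(tert-butyldiphenylsilyl)oxy]-9-hydroxy-8-(2-methylpropanoyloxy)germacra-1(10)E,4E,11(13)-trien-12,6-olid-14-oate | C=C1C(=O)O[C@@H]2/C=C(/CO[Si](c3ccccc3)(c3ccccc3)C(C)(C)C)C[C@H](O[Si](C)(C)C(C)(C)C)/C=C(/C(=O)OC)[C@H](O)[C@@H](OC(=O)C(C)C)[C@@H]12 | intermediate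
29 | methyl (2S,6R,7S,8S,9S)-9-acetoxy-2-[(tert-butyldimethylsilyl)oxy]-15-[(tert-butyldiphenylsilyl)oxy]-8-(2-methylpropanoyloxy)germacra-1(10)E,4E,11(13)-trien-12,6-olid-14-oate | C=C1C(=O)O[C@@H]2/C=C(/CO[Si](c3ccccc3)(c3ccccc3)C(C)(C)C)C[C@H](O[Si](C)(C)C(C)(C)C)/C=C(/C(=O)OC)[C@H](OC(C)=O)[C@@H](OC(=O)C(C)C)[C@@H]12 | intermediate
30 | methyl (2S,6R,7S,8S,9S)-9-acetoxy-2,15-dihydroxy-8-(2-methylpropanoyloxy)germacra-1(10)E,4E,11(13)-trien-12,6-olid-14-oate (CNP0301018.3) | C=C1C(=O)O[C@@H]2/C=C(/CO)C[C@H](O)/C=C(/C(=O)OC)[C@H](OC(C)=O)[C@@H](OC(=O)C(C)C)[C@@H]12 | target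

**Step count and risks**

Total step count: 18. Longest linear sequence: 12 steps (steps 1–6, then 13–18).

Step 10 (the proposed photochemical alkoxycarbonylethynylation). The bromopropiolate may be consumed by hydride transfer or oligomerisation before the radical reaches it, and the small ethynyl group may give only moderate trans selectivity. The fallback uses known chemistry and sets out from 15. One-pot i-Bu2AlH reduction of both esters and Ohira–Bestmann homologation gives (4S,5S)-4,5-diethynyl-2,2-dimethyl-1,3-dioxolane F1. Monolithiation (LiN(SiMe3)2, 1.0 equiv, THF, −78 °C) and ClCO2Me then give ynoate 20, statistically and with recycling of F1, and the route is rejoined at 20. No radical is formed, so both tartrate centres are carried through unchanged.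

Step 13 (allylboration–lactonisation). The ester-deactivated, γ-branched boronate and the β,β-disubstituted enal are both sluggish partners, and two stereocentres depend on one transition state. The fallback sets out from 23. KHF2 in aqueous MeOH converts it into potassium trifluoro{(2Z)-2-(methoxycarbonyl)-3-[(4S,5S)-5-(3-methoxy-3-oxoprop-1-en-2-yl)-2,2-dimethyl-1,3-dioxolan-4-yl]prop-2-en-1-yl}borate F2. BF3·OEt2 in CH2Cl2 at −78 °C releases the much more electrophilic allyldifluoroborane, which adds to 12 through the same closed transition state (Batey-type allylation) to give methyl (3S,4R,5E,8S)-8-[(tert-butyldimethylsilyl)oxy]-6-{[(tert-butyldiphenylsilyl)oxy]methyl}-4-hydroxy-3-[(4S,5S)-5-(3-methoxy-3-oxoprop-1-en-2-yl)-2,2-dimethyl-1,3-dioxolan-4-yl]-2-methylidenedeca-5,9-dienoate F3. PPTS closes the lactone and the route is rejoined at 25.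

Step 14 (ring-closing metathesis to a ten-membered trisubstituted enoate). The hindered 2-substituted acrylate and the rigid trans-dioxolane may favour oligomers over the ring. The fallback sets out from 25 and changes the order of events. The acetonide is removed first (80 % aq. AcOH, 40 °C) to give the 8,9-diol of 25 with unchanged configuration F4. Ring-closing metathesis is then run on F4, which is conformationally unlocked and whose free C9 allylic hydroxyl assists ruthenium carbene transfer to the acrylate. This gives 27 directly, and the route is rejoined at 27.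

**Further compounds**
F1 | step 10 | (4S,5S)-4,5-diethynyl-2,2-dimethyl-1,3-dioxolane | C#C[C@@H]1OC(C)(C)O[C@H]1C#C
F2 | step 13 | potassium trifluoro{(2Z)-2-(methoxycarbonyl)-3-[(4S,5S)-5-(3-methoxy-3-oxoprop-1-en-2-yl)-2,2-dimethyl-1,3-dioxolan-4-yl]prop-2-en-1-yl}borate | [K+].COC(=O)/C(C[B-](F)(F)F)=C\[C@@H]1OC(C)(C)O[C@H]1C(=C)C(=O)OC
F3 | step 13 | methyl (3S,4R,5E,8S)-8-[(tert-butyldimethylsilyl)oxy]-6-{[(tert-butyldiphenylsilyl)oxy]methyl}-4-hydroxy-3-[(4S,5S)-5-(3-methoxy-3-oxoprop-1-en-2-yl)-2,2-dimethyl-1,3-dioxolan-4-yl]-2-methylidenedeca-5,9-dienoate | COC(=O)C(=C)[C@@H]([C@H](O)/C=C(/CO[Si](c1ccccc1)(c1ccccc1)C(C)(C)C)C[C@H](O[Si](C)(C)C(C)(C)C)C=C)[C@@H]2OC(C)(C)O[C@H]2C(=C)C(=O)OC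
F4 | step 14 | 8,9-diol of 25 (isopropylidene group removed, configuration unchanged) | C=C1C(=O)O[C@H](/C=C(/CO[Si](c2ccccc2)(c2ccccc2)C(C)(C)C)C[C@H](O[Si](C)(C)C(C)(C)C)C=C)[C@H]1[C@H](O)[C@@H](O)C(=C)C(=O)OC
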